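## Retrosynthetic overview

1. The target 27 comes from hepta-acetate 26 by global deacetylation.
2. 26 is cut across the cyclohexene by an enantioselective endo [4+2] cycloaddition into dienophile 14 (prenyl chalcone, 2'-OH free) and diene 23 (dehydroprenyl chalcone tetra-acetate).
3. 14 comes from a Claisen–Schmidt condensation of prenyl ketone 11 with aldehyde 4; 11 is built on resorcinol by two directed ortho-metalations.
4. 23 comes from a Suzuki–Miyaura coupling of iodo-chalcone tetra-acetate 20 with dienylboronate 22; 20 comes from iodo ketone 17 and the same aldehyde 4.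
5. Ring order: every benzene ring is resorcinol; the cyclohexene is the only ring made, in the penultimate step.

Locants used below: cyclohexene C1'' (bears CH3), C2'' (=CH), C3'' (bears the chalcone aryl), C4'' (bears the aroyl group), C5'' (bears the 2,4-dioxygenated phenyl), C6'' (CH2). The target is (3''S,4''R,5''S), with 3'',4''-cis and 4'',5''-trans; in cyclohex-2-en-1-yl numbering this is (1S,5S,6R).

Assumption: the (R)-VANOL borate is taken to leave open the enone face that gives the (3''S,4''R,5''S) series (assigned from a model of the spiro-borate, not from a recalled result); if the first run gives the mirror-image series, (S)-VANOL is used with nothing else changed.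

## Route

**Aldehyde 4 (used twice)**

Step 1
Reactants: 1 resorcinol
Product: 3 2,4-dihydroxybenzaldehyde, via iminium chloride 2 (not isolated)
Conditions: POCl3, DMF, MeCN, −15 °C → rt; then H2O, 50 °C
Reagents that add atoms: N,N-dimethylformamide CN(C)C=O; water O
Why: Vilsmeier–Haack formylation attacks resorcinol at C4 (para to one OH, ortho to the other) and hydrolysis of the iminium salt gives the aldehyde.

Step 2
Reactants: 3 2,4-dihydroxybenzaldehyde
Product: 4 2,4-bis(methoxymethoxy)benzaldehyde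
Conditions: MOMCl, i-Pr2NEt, CH2Cl2, 0 °C → reflux
Reagents that add atoms: chloromethyl methyl ether COCCl
Why: O-alkylation of both phenols (Williamson-type acetal protection) gives base-stable MOM ethers for the later aldol condensations.

**Dienophile 14**

Step 3
Reactants: 1 resorcinol
Product: 5 1,3-bis(methoxymethoxy)benzene
Conditions: MOMCl, i-Pr2NEt, CH2Cl2, 0 °C → rt
Reagents that add atoms: chloromethyl methyl ether COCCl
Why: Williamson-type MOM protection installs the two ortho-directing groups needed for the metalations.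

Step 4
Reactants: 5 1,3-bis(methoxymethoxy)benzene; 6 prenyl bromide
Product: 8 1,3-bis(methoxymethoxy)-2-(3-methylbut-2-en-1-yl)benzene, via aryllithium 7 (not isolated)
Conditions: n-BuLi, THF, 0 °C; CuBr·SMe2 (10 mol %), then 6, −78 °C → rt
Reagents that add atoms: none
Why: Directed ortho-metalation occurs at C2 between the two OMOM groups, and SN2 allylation at the unhindered CH2 of prenyl bromide gives the linear prenyl arene.

Step 5
Reactants: 8 1,3-bis(methoxymethoxy)-2-(3-methylbut-2-en-1-yl)benzene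
Product: 11 1-[2,4-bis(methoxymethoxy)-3-(3-methylbut-2-en-1-yl)phenyl]ethan-1-one, via aryllithium 9 (not isolated), via lithium hemiaminal alkoxide 10 (not isolated)
Conditions: s-BuLi, TMEDA, THF, −78 °C; then MeC(O)N(OMe)Me, −78 → 0 °C; H2O
Reagents that add atoms: N-methoxy-N-methylacetamide CC(=O)N(C)OC
Why: A second, kinetically controlled directed ortho-metalation at C4 followed by Weinreb ketone synthesis gives the methyl ketone, the chelated tetrahedral adduct preventing over-addition.

Step 6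
Reactants: 11 1-[2,4-bis(methoxymethoxy)-3-(3-methylbut-2-en-1-yl)phenyl]ethan-1-one; 4 2,4-bis(methoxymethoxy)benzaldehyde
Product: 12 (E)-1-[2,4-bis(methoxymethoxy)-3-(3-methylbut-2-en-1-yl)phenyl]-3-[2,4-bis(methoxymethoxy)phenyl]prop-2-en-1-one
Conditions: KOH, EtOH–H2O, rt
Reagents that add atoms: none
Why: Claisen–Schmidt (crossed aldol) condensation with a non-enolisable aldehyde, the E1cB dehydration giving the thermodynamically favoured E-enone.

Step 7
Reactants: 12 tetra-MOM prenyl chalcone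
Product: 13 (E)-1-[2,4-dihydroxy-3-(3-methylbut-2-en-1-yl)phenyl]-3-(2,4-dihydroxyphenyl)prop-2-en-1-one
Conditions: 3 M aq HCl, MeOH, 45 °C, dark
Reagents that add atoms: none
Why: Acid-catalysed methanolysis of the four MOM acetals (transacetalisation) is mild enough to leave the prenyl alkene and the E-enone untouched.

Step 8
Reactants: 13 tetrahydroxy prenyl chalcone
Product: 14 4-[(1E)-3-[4-(acetyloxy)-2-hydroxy-3-(3-methylbut-2-en-1-yl)phenyl]-3-oxoprop-1-en-1-yl]benzene-1,3-diyl diacetate
Conditions: Ac2O (3.1 equiv), pyridine, CH2Cl2, −10 → 0 °C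
Reagents that add atoms: acetic anhydride CC(=O)OC(C)=O
Why: Chemoselective O-acylation takes the three unhindered phenols, while the 2'-OH, hydrogen-bonded to the ketone and flanked by the prenyl group, stays free for boron chelation.

**Diene 23**

Step 9
Reactants: 1 resorcinol
Product: 15 1-(2,4-dihydroxyphenyl)ethan-1-one
Conditions: AcOH, ZnCl2, 140 °C; dilute HCl work-up
Reagents that add atoms: acetic acid CC(=O)O
Why: Nencki reaction (ZnCl2-mediated Friedel–Crafts C-acylation) at C4 of resorcinol, activated by both hydroxyls.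

Step 10
Reactants: 15 1-(2,4-dihydroxyphenyl)ethan-1-one
Product: 16 1-(2,4-dihydroxy-3-iodophenyl)ethan-1-one
Conditions: I2 (0.4 equiv), HIO3 (0.2 equiv), EtOH–H2O, 35 °C
Reagents that add atoms: iodine II; iodic acid OI(=O)=O
Why: Electrophilic aromatic iodination (iodic acid re-oxidises iodide so all iodine is used) goes to C3 between the two hydroxyls, the most nucleophilic site of the chelated ketone; the minor 5-iodo isomer is removed by crystallisation.

Step 11
Reactants: 16 1-(2,4-dihydroxy-3-iodophenyl)ethan-1-one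
Product: 17 1-[3-iodo-2,4-bis(methoxymethoxy)phenyl]ethan-1-one
Conditions: NaH (2.4 equiv), MOMCl, DMF, 0 °C → rt
Reagents that add atoms: chloromethyl methyl ether COCCl
Why: Williamson-type alkylation of the bis-phenoxide, the sodium salt breaking the chelate that otherwise shields the hindered 2-OH.

Step 12
Reactants: 17 1-[3-iodo-2,4-bis(methoxymethoxy)phenyl]ethan-1-one; 4 2,4-bis(methoxymethoxy)benzaldehyde
Product: 18 (E)-1-[3-iodo-2,4-bis(methoxymethoxy)phenyl]-3-[2,4-bis(methoxymethoxy)phenyl]prop-2-en-1-one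
Conditions: KOH, EtOH–H2O, rt
Reagents that add atoms: none
Why: Claisen–Schmidt condensation gives the E-chalcone; the aryl iodide is inert to aqueous hydroxide at room temperature.

Step 13
Reactants: 18 tetra-MOM iodo chalcone
Product: 19 (E)-1-(2,4-dihydroxy-3-iodophenyl)-3-(2,4-dihydroxyphenyl)prop-2-en-1-one
Conditions: 3 M aq HCl, MeOH, 45 °C, dark
Reagents that add atoms: none
Why: Acid-catalysed methanolysis of the MOM acetals is done before the acid-sensitive diene is introduced.

Step 14
Reactants: 19 tetrahydroxy iodo chalcone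
Product: 20 4-[(1E)-3-[2,4-bis(acetyloxy)-3-iodophenyl]-3-oxoprop-1-en-1-yl]benzene-1,3-diyl diacetate
Conditions: Ac2O (excess), pyridine, DMAP (cat.), CH2Cl2, rt
Reagents that add atoms: acetic anhydride CC(=O)OC(C)=O
Why: DMAP-catalysed exhaustive O-acylation also caps the chelated 2'-OH, so this chalcone cannot bind boron and act as a dienophile later.

Step 15
Reactants: 21 2-methylbut-1-en-3-yne
Product: 22 (E)-4,4,5,5-tetramethyl-2-(3-methylbuta-1,3-dien-1-yl)-1,3,2-dioxaborolane
Conditions: HBpin, Cp2Zr(H)Cl (5 mol %), Et3N (10 mol %), CH2Cl2, rt, sealed vessel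
Reagents that add atoms: pinacolborane CC1(C)OBOC1(C)C
Why: Zirconocene-catalysed hydroboration adds H–B syn across the alkyne only, with boron at the terminal carbon, which sets the E geometry of the dienylboronate.

Step 16
Reactants: 20 iodo chalcone tetra-acetate; 22 (E)-dienylboronate
Product: 23 4-[(1E)-3-[2,4-bis(acetyloxy)-3-[(1E)-3-methylbuta-1,3-dien-1-yl]phenyl]-3-oxoprop-1-en-1-yl]benzene-1,3-diyl diacetate
Conditions: Pd(OAc)2 (5 mol %), 2-dicyclohexylphosphino-2',6'-dimethoxybiphenyl (SPhos, 10 mol %), anhydrous K3PO4, toluene, 60 °C; aqueous work-up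
Reagents that add atoms: none
Why: Suzuki–Miyaura coupling, in which oxidative addition of the di-ortho-substituted iodide to zerovalent palladium and transmetalation are carried by the bulky biaryl phosphine, proceeds with retention of the E-alkene and the anhydrous phosphate spares the aryl acetates.

**Fragment union and end game**

Step 17
Reactants: 14 dienophile triacetate; 23 diene tetra-acetate
Product: 26 (3''S,4''R,5''S)-hepta-acetate cycloadduct with only the 2-OH of the prenylated benzoyl ring free, via dienophile borate 24 (not isolated), via cycloadduct borate 25 (not isolated)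
Conditions: (R)-VANOL (1.2 equiv), BH3·THF (1.2 equiv), AcOH (1.2 equiv), THF, rt; add 14, rt, 1 h; evaporate; 23 (1.3 equiv), PhCF3, 40 °C, 36 h; H2O work-up; SiO2 chromatography to remove the exo isomer
Reagents that add atoms: none
Why: Boron-templated asymmetric Diels–Alder reaction in which the E-enone fixes 4'',5''-trans, endo approach of the E-diene fixes 3'',4''-cis, and the chiral spiro-borate shields one enone face to set the absolute configuration (3''S,4''R,5''S), with the unsubstituted diene terminus bonding to the enone β-carbon.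

Step 18
Reactants: 26 hepta-acetate cycloadduct
Product: 27 (E)-1-[3-[(1S,5S,6R)-6-[2,4-dihydroxy-3-(3-methylbut-2-en-1-yl)benzoyl]-5-(2,4-dihydroxyphenyl)-3-methylcyclohex-2-en-1-yl]-2,4-dihydroxyphenyl]-3-(2,4-dihydroxyphenyl)prop-2-en-1-one
Conditions: K2CO3 (0.5 equiv), degassed MeOH, 0 °C → rt, argon; then pH 6 phosphate buffer
Reagents that add atoms: none
Why: Base-catalysed transesterification (methanolysis) of the seven aryl acetates is mild and acid-free, avoiding ketalisation and prenyl cyclisation, and is kept short and cold to limit C4'' epimerisation and chalcone–flavanone isomerisation.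

## Compound list

1 | resorcinol (benzene-1,3-diol) | Oc1cccc(O)c1 | starting material
2 | [(2,4-dihydroxyphenyl)methylidene]dimethylammonium chloride, formed in the flask | C[N+](C)=Cc1ccc(O)cc1O.[Cl-] | intermediate
3 | 2,4-dihydroxybenzaldehyde | O=Cc1ccc(O)cc1O | intermediate
4 | 2,4-bis(methoxymethoxy)benzaldehyde | COCOc1ccc(C=O)c(OCOC)c1 | intermediate
5 | 1,3-bis(methoxymethoxy)benzene | COCOc1cccc(OCOC)c1 | intermediate
6 | prenyl bromide (1-bromo-3-methylbut-2-ene) | CC(C)=CCBr | starting material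
7 | [2,6-bis(methoxymethoxy)phenyl]lithium, formed in the flask | [Li]c1c(OCOC)cccc1OCOC | intermediate
8 | 1,3-bis(methoxymethoxy)-2-(3-methylbut-2-en-1-yl)benzene | COCOc1cccc(OCOC)c1CC=C(C)C | intermediate
9 | [2,4-bis(methoxymethoxy)-3-(3-methylbut-2-en-1-yl)phenyl]lithium, formed in the flask | [Li]c1ccc(OCOC)c(CC=C(C)C)c1OCOC | intermediate
10 | lithium 1-[2,4-bis(methoxymethoxy)-3-(3-methylbut-2-en-1-yl)phenyl]-1-[methoxy(methyl)amino]ethan-1-olate, formed in the flask | CC([O-])(N(C)OC)c1ccc(OCOC)c(CC=C(C)C)c1OCOC.[Li+] | intermediate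
11 | 1-[2,4-bis(methoxymethoxy)-3-(3-methylbut-2-en-1-yl)phenyl]ethan-1-one | CC(=O)c1ccc(OCOC)c(CC=C(C)C)c1OCOC | intermediate
12 | (E)-1-[2,4-bis(methoxymethoxy)-3-(3-methylbut-2-en-1-yl)phenyl]-3-[2,4-bis(methoxymethoxy)phenyl]prop-2-en-1-one | COCOc1ccc(/C=C/C(=O)c2ccc(OCOC)c(CC=C(C)C)c2OCOC)c(OCOC)c1 | intermediate
13 | (E)-1-[2,4-dihydroxy-3-(3-methylbut-2-en-1-yl)phenyl]-3-(2,4-dihydroxyphenyl)prop-2-en-1-one | CC(C)=CCc1c(O)ccc(C(=O)/C=C/c2ccc(O)cc2O)c1O | intermediate
14 | 4-[(1E)-3-[4-(acetyloxy)-2-hydroxy-3-(3-methylbut-2-en-1-yl)phenyl]-3-oxoprop-1-en-1-yl]benzene-1,3-diyl diacetate (dienophile) | CC(C)=CCc1c(OC(C)=O)ccc(C(=O)/C=C/c2ccc(OC(C)=O)cc2OC(C)=O)c1O | intermediate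
15 | 1-(2,4-dihydroxyphenyl)ethan-1-one | CC(=O)c1ccc(O)cc1O | intermediate
16 | 1-(2,4-dihydroxy-3-iodophenyl)ethan-1-one | CC(=O)c1ccc(O)c(I)c1O | intermediate
17 | 1-[3-iodo-2,4-bis(methoxymethoxy)phenyl]ethan-1-one | CC(=O)c1ccc(OCOC)c(I)c1OCOC | intermediate
18 | (E)-1-[3-iodo-2,4-bis(methoxymethoxy)phenyl]-3-[2,4-bis(methoxymethoxy)phenyl]prop-2-en-1-one | COCOc1ccc(/C=C/C(=O)c2ccc(OCOC)c(I)c2OCOC)c(OCOC)c1 | intermediate
19 | (E)-1-(2,4-dihydroxy-3-iodophenyl)-3-(2,4-dihydroxyphenyl)prop-2-en-1-one | O=C(/C=C/c1ccc(O)cc1O)c1ccc(O)c(I)c1O | intermediate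
20 | 4-[(1E)-3-[2,4-bis(acetyloxy)-3-iodophenyl]-3-oxoprop-1-en-1-yl]benzene-1,3-diyl diacetate | CC(=O)Oc1ccc(/C=C/C(=O)c2ccc(OC(C)=O)c(I)c2OC(C)=O)c(OC(C)=O)c1 | intermediate
21 | 2-methylbut-1-en-3-yne | C=C(C)C#C | starting material
22 | (E)-4,4,5,5-tetramethyl-2-(3-methylbuta-1,3-dien-1-yl)-1,3,2-dioxaborolane | C=C(C)/C=C/B1OC(C)(C)C(C)(C)O1 | intermediate
23 | 4-[(1E)-3-[2,4-bis(acetyloxy)-3-[(1E)-3-methylbuta-1,3-dien-1-yl]phenyl]-3-oxoprop-1-en-1-yl]benzene-1,3-diyl diacetate (diene) | C=C(C)/C=C/c1c(OC(C)=O)ccc(C(=O)/C=C/c2ccc(OC(C)=O)cc2OC(C)=O)c1OC(C)=O | intermediate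
24 | borate formed in the flask from 14, BH3 and (R)-VANOL: the 2-oxygen of the benzoyl ring of 14 is bound to boron, which carries (R)-3,3'-diphenyl-2,2'-binaphthalene-1,1'-diolate and is chelated by the ketone oxygen (R axis not encoded in the SMILES) | CC(C)=CCc1c(OC(C)=O)ccc(C(=O)/C=C/c2ccc(OC(C)=O)cc2OC(C)=O)c1OB1Oc2c(-c3c(O1)c4ccccc4cc3-c3ccccc3)c(-c3ccccc3)cc3ccccc23 | intermediate
25 | the same (R)-VANOL borate carrying the (3''S,4''R,5''S) cycloadduct, formed in the flask (R axis not encoded in the SMILES) | CC(C)=CCc1c(OC(C)=O)ccc(C(=O)[C@H]2[C@@H](c3c(OC(C)=O)ccc(C(=O)/C=C/c4ccc(OC(C)=O)cc4OC(C)=O)c3OC(C)=O)C=C(C)C[C@@H]2c2ccc(OC(C)=O)cc2OC(C)=O)c1OB1Oc2c(-c3c(O1)c4ccccc4cc3-c3ccccc3)c(-c3ccccc3)cc3ccccc23 | intermediate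
26 | (3''S,4''R,5''S)-hepta-acetate of 27: every phenol acetylated except the 2-OH (ortho to the ketone) of the prenylated benzoyl ring; 3'',4''-cis and 4'',5''-trans | CC(C)=CCc1c(OC(C)=O)ccc(C(=O)[C@H]2[C@@H](c3c(OC(C)=O)ccc(C(=O)/C=C/c4ccc(OC(C)=O)cc4OC(C)=O)c3OC(C)=O)C=C(C)C[C@@H]2c2ccc(OC(C)=O)cc2OC(C)=O)c1O | intermediate
27 | (E)-1-[3-[(1S,5S,6R)-6-[2,4-dihydroxy-3-(3-methylbut-2-en-1-yl)benzoyl]-5-(2,4-dihydroxyphenyl)-3-methylcyclohex-2-en-1-yl]-2,4-dihydroxyphenyl]-3-(2,4-dihydroxyphenyl)prop-2-en-1-one | CC(C)=CCc1c(O)ccc(C(=O)[C@H]2[C@@H](c3c(O)ccc(C(=O)/C=C/c4ccc(O)cc4O)c3O)C=C(C)C[C@@H]2c2ccc(O)cc2O)c1O | target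

## Step count and risks

Total step count: 18. Longest linear sequence: 9 steps (steps 9, 10, 11, 12, 13, 14, 16, 17, 18).

**Step 5 (second metalation and acylation).** The prenyl CH2 is both benzylic and allylic and may be deprotonated in place of the ring, and the Weinreb amide may be enolised. The fallback leaves organolithium chemistry for an aromatic Claisen rearrangement; it sets out from 15 and comes back at 11. Ketone 15 is O-alkylated at the non-chelated 4-OH with 3-chloro-3-methylbut-1-yne (K2CO3, KI, acetone, reflux) to give 1-[2-hydroxy-4-[(2-methylbut-3-yn-2-yl)oxy]phenyl]ethan-1-one F1. Semi-hydrogenation (H2, Pd/CaCO3 poisoned with Pb(OAc)2, quinoline, EtOAc) gives 1-[2-hydroxy-4-[(2-methylbut-3-en-2-yl)oxy]phenyl]ethan-1-one F2. Heating in N,N-diethylaniline at 130 °C moves the allyl unit by [3,3] shift to C3, giving 1-[2,4-dihydroxy-3-(3-methylbut-2-en-1-yl)phenyl]ethan-1-one F3. Bis-MOM protection (NaH, MOMCl, DMF) then gives 11.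

**Step 16 (Suzuki–Miyaura coupling).** The iodide sits between two acetoxy groups, and the base may cleave aryl acetates. The fallback replaces the boron coupling by a Heck reaction and elimination; it sets out from 20 and comes back at 23. Iodide 20 and 2-methylbut-3-en-2-ol (Pd(OAc)2, P(o-tol)3, Et3N, MeCN, 80 °C) give 4-[(1E)-3-[2,4-bis(acetyloxy)-3-[(1E)-3-hydroxy-3-methylbut-1-en-1-yl]phenyl]-3-oxoprop-1-en-1-yl]benzene-1,3-diyl diacetate F4. Dehydration of this tertiary allylic alcohol (MsCl, Et3N, CH2Cl2, 0 °C → rt) gives diene 23.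

**Step 17 (asymmetric Diels–Alder reaction).** Endo/exo selectivity with this hindered diene may be modest, conversion may be slow, and the sense of induction rests on the assumption above. The fallback gives up asymmetric induction for resolution; it sets out from 14 and 23 and comes back at 26. The two are combined over silica-supported silver nanoparticles (Ag/SiO2, CH2Cl2, 50 °C), a promoter that tends to favour the endo adduct. This gives racemic endo adduct, that is 26 together with its mirror image, the (3''R,4''S,5''R)-hepta-acetate F5. Preparative HPLC on an amylose tris(3,5-dimethylphenylcarbamate) phase separates them, and 26 goes on to step 18.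

## Further compounds

F1 | step 5 | 1-[2-hydroxy-4-[(2-methylbut-3-yn-2-yl)oxy]phenyl]ethan-1-one | CC(=O)c1ccc(OC(C)(C)C#C)cc1O
F2 | step 5 | 1-[2-hydroxy-4-[(2-methylbut-3-en-2-yl)oxy]phenyl]ethan-1-one | CC(=O)c1ccc(OC(C)(C)C=C)cc1O
F3 | step 5 | 1-[2,4-dihydroxy-3-(3-methylbut-2-en-1-yl)phenyl]ethan-1-one | CC(=O)c1ccc(O)c(CC=C(C)C)c1O
F4 | step 16 | 4-[(1E)-3-[2,4-bis(acetyloxy)-3-[(1E)-3-hydroxy-3-methylbut-1-en-1-yl]phenyl]-3-oxoprop-1-en-1-yl]benzene-1,3-diyl diacetate | CC(C)(O)/C=C/c1c(OC(C)=O)ccc(C(=O)/C=C/c2ccc(OC(C)=O)cc2OC(C)=O)c1OC(C)=O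
F5 | step 17 | (3''R,4''S,5''R)-hepta-acetate, the mirror image of 26 | CC(C)=CCc1c(OC(C)=O)ccc(C(=O)[C@@H]2[C@H](c3c(OC(C)=O)ccc(C(=O)/C=C/c4ccc(OC(C)=O)cc4OC(C)=O)c3OC(C)=O)C=C(C)C[C@H]2c2ccc(OC(C)=O)cc2OC(C)=O)c1O
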